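**Plan**

- Azulene numbering is used for the bicycle: C3 carries OH and isopropyl, C3a–H and C8a–CH3 are the ring-fusion atoms, C4 carries the ester, C5=C6 is the olefin. Retrosynthesis first cuts the ester C–O bond, then takes the C4 carbinol back to a β-hydroxy enone, and the enone back to a cyclohept-7-en-4-one.
- The seven-membered ring is then cut at C3a–C8a and C5–C6 in one (4+3) event. The segment C3a–C4–C5 has oxygen on its central carbon (oxyallyl unit), C6–C7–C8–C8a is the diene, and the C3 tertiary carbinol next to C3a is a former epoxide oxygen. This C3–OH/C4–O array flanking C3a is what allows an intramolecular epoxy enolsilane cycloaddition.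
- Forward: a dienyl iodide and a (Z)-iodo allylic alcohol are joined (sp3–sp2 coupling), then epoxidized and converted to the epoxy methyl ketone and its enol silane. Both rings then arise at once from this acyclic chain (tether C1–C2). The C7=C8 olefin left by the diene is moved to C5=C6 by hydrogenation and dehydrogenation.
- Stereochemistry: the Sharpless epoxidation sets C3 and, by inversion in the cycloaddition, C3a. The (E)-tethered diene in an extended transition state sets C8a (trans fusion). C4 is set by hydride delivery directed by the C3 hydroxyl.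

Key step: step 10

Assumption: compounds 2 and 6 are taken as purchasable in the stated isomeric purity, and cycloadduct 18 is taken to be isolated as its C3 triethylsilyl ether (silyl transfer from the enol oxygen).

**Route**

Step 1
Reactants: 1 but-3-yn-1-ol; 2 (E)-1-bromoprop-1-ene
Product: 4 (3E,5E)-3-methylhepta-3,5-dien-1-ol, via alkenylalane 3 (not isolated)
Conditions: Me3Al (3 equiv), Cp2ZrCl2 (0.25 equiv), CH2Cl2, 0 °C to rt; then 2, Pd(PPh3)4 (5 mol %), ZnCl2 (1 equiv), THF, rt; 1 M HCl work-up
Reagents that add atoms: trimethylaluminium C[Al](C)C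
Why: Zirconium-catalysed syn-carboalumination (Negishi) adds methyl and aluminium across the alkyne regio- and stereoselectively, and the palladium/zinc-cocatalysed Negishi coupling proceeds with retention at both sp2 carbons, which should set the (3E,5E)-diene.

Step 2
Reactants: 4 (3E,5E)-3-methylhepta-3,5-dien-1-ol
Product: 5 (2E,4E)-7-iodo-5-methylhepta-2,4-diene
Conditions: PPh3, imidazole, I2, CH2Cl2, 0 °C
Reagents that add atoms: iodine [I][I]
Why: Appel-type iodination of the primary alcohol (SN2 on the alkoxyphosphonium ion) under neutral conditions that should leave the diene untouched.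

Step 3
Reactants: 6 4-methylpent-2-yn-1-ol
Product: 8 (2Z)-3-iodo-4-methylpent-2-en-1-ol, via cyclic alkenylaluminate 7 (not isolated)
Conditions: NaAlH2(OCH2CH2OMe)2 (Red-Al, 1.2 equiv), THF, 0 °C to rt; then I2, −78 to 0 °C
Reagents that add atoms: iodine [I][I]
Why: Hydroxyl-directed trans-hydroalumination places aluminium on C3 in a five-membered alkoxyaluminate, and iodinolysis with retention should give the (Z)-iodide with iodine cis to CH2OH.

Step 4
Reactants: 5 (2E,4E)-7-iodo-5-methylhepta-2,4-diene; 8 (2Z)-3-iodo-4-methylpent-2-en-1-ol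
Product: 11 (2E,6E,8E)-6-methyl-3-(propan-2-yl)deca-2,6,8-trien-1-ol, via alkyllithium 9 (not isolated), via lithium alkylborate 10 (not isolated)
Conditions: 5, t-BuLi (2.1 equiv), Et2O, −78 °C; B-methoxy-9-BBN, THF, −78 °C to rt; then 8, Pd(dppf)Cl2 (5 mol %), K3PO4 (3 M aq), DMF, rt
Reagents that add atoms: none
Why: B-alkyl Suzuki–Miyaura coupling through the lithium alkyl(methoxy)borate; retention at the vinyl iodide places the alkyl chain cis to CH2OH, which is the (2E) trisubstituted olefin.

Step 5
Reactants: 11 (2E,6E,8E)-6-methyl-3-(propan-2-yl)deca-2,6,8-trien-1-ol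
Product: 12 [(2R,3R)-3-[(3E,5E)-3-methylhepta-3,5-dien-1-yl]-3-(propan-2-yl)oxiran-2-yl]methanol
Conditions: Ti(OiPr)4 (10 mol %), D-(−)-diethyl tartrate (12 mol %), t-BuOOH (2 equiv, isooctane), 4 Å molecular sieves, CH2Cl2, −20 °C
Reagents that add atoms: tert-butyl hydroperoxide CC(C)(C)OO
Why: Sharpless asymmetric epoxidation acts only on the allylic alcohol (the diene is not touched); the D-tartrate ligand should give the (2R,3R) oxirane, the mirror-image sense of that obtained from geraniol-type substrates with the L-tartrate, with the chain and CH2OH cis as fixed by the (2E) olefin.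

Step 6
Reactants: 12 [(2R,3R)-3-[(3E,5E)-3-methylhepta-3,5-dien-1-yl]-3-(propan-2-yl)oxiran-2-yl]methanol
Product: 13 (2S,3R)-3-[(3E,5E)-3-methylhepta-3,5-dien-1-yl]-3-(propan-2-yl)oxirane-2-carbaldehyde
Conditions: Dess–Martin periodinane, NaHCO3, CH2Cl2, 0 °C to rt
Reagents that add atoms: none
Why: Buffered Dess–Martin oxidation of the primary epoxy alcohol should give the aldehyde without epoxide opening or epimerization (the descriptor at C2 changes only by priority).

Step 7
Reactants: 13 (2S,3R)-3-[(3E,5E)-3-methylhepta-3,5-dien-1-yl]-3-(propan-2-yl)oxirane-2-carbaldehyde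
Product: 14 1-[(2R,3R)-3-[(3E,5E)-3-methylhepta-3,5-dien-1-yl]-3-(propan-2-yl)oxiran-2-yl]ethan-1-ol (both carbinol epimers)
Conditions: MeMgBr (1.2 equiv), THF, −78 °C; aq NH4Cl
Reagents that add atoms: methylmagnesium bromide C[Mg]Br
Why: Grignard 1,2-addition to the aldehyde at low temperature is faster than epoxide opening; the new carbinol centre is not controlled because it is removed in step 8.

Step 8
Reactants: 14 1-[(2R,3R)-3-[(3E,5E)-3-methylhepta-3,5-dien-1-yl]-3-(propan-2-yl)oxiran-2-yl]ethan-1-ol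
Product: 15 1-[(2S,3R)-3-[(3E,5E)-3-methylhepta-3,5-dien-1-yl]-3-(propan-2-yl)oxiran-2-yl]ethan-1-one
Conditions: Dess–Martin periodinane, NaHCO3, CH2Cl2, 0 °C to rt
Reagents that add atoms: none
Why: Dess–Martin oxidation of the secondary alcohol converges both epimers to the epoxy methyl ketone.

Step 9
Reactants: 15 1-[(2S,3R)-3-[(3E,5E)-3-methylhepta-3,5-dien-1-yl]-3-(propan-2-yl)oxiran-2-yl]ethan-1-one
Product: 16 triethyl({1-[(2S,3R)-3-[(3E,5E)-3-methylhepta-3,5-dien-1-yl]-3-(propan-2-yl)oxiran-2-yl]ethenyl}oxy)silane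
Conditions: TESOTf (1.3 equiv), Et3N (3 equiv), CH2Cl2, −78 °C; cold aq NaHCO3
Reagents that add atoms: triethylsilyl trifluoromethanesulfonate CC[Si](CC)(CC)OS(=O)(=O)C(F)(F)F
Why: Soft enolization of the methyl ketone with silyl triflate and amine should give the less substituted enol silane, and the excess amine keeps the medium non-acidic so that the epoxide survives.

Step 10
Reactants: 16 triethyl({1-[(2S,3R)-3-[(3E,5E)-3-methylhepta-3,5-dien-1-yl]-3-(propan-2-yl)oxiran-2-yl]ethenyl}oxy)silane
Product: 18 (3R,3aR,6R,8aR)-6,8a-dimethyl-3-(propan-2-yl)-3-[(triethylsilyl)oxy]-2,3,3a,5,6,8a-hexahydroazulen-4(1H)-one, via silylated oxiranium triflate 17 (not isolated)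
Conditions: TESOTf (10–20 mol %), CH2Cl2 (0.01 M), −78 °C; then Et3N
Reagents that add atoms: none
Why: Catalytic TESOTf silylates the epoxide oxygen; the C–O bond next to the enol silane ionizes toward a 2-(silyloxy)allyl cation while the fully substituted diene terminus attacks that carbon from the backside, the enol silane terminus then closes onto the far end of the allyl cation, and the silyl group on the carbonyl oxygen is passed to the next epoxide, so that 16 is isomerized to 18. The closest known reaction type is the silyl-triflate-catalysed intramolecular (4+3) cycloaddition of epoxy enolsilanes with tethered dienes (an oxyallyl cation cycloaddition). The cyclopentane closes through the C3a–C8a bond, 5-exo with respect to the attacking diene double bond, and the cycloheptene closes through the C5–C6 bond, 7-endo with respect to the allyl cation, both within one extended (chair-like) transition state. C3 keeps the epoxide configuration because its C–O bond is not broken, C3a is set by inversion at the epoxide carbon, C8a by the diene face that the short tether on the E position allows in the extended transition state (C8a–CH3 anti to C3a–H, trans fusion), and C6 by suprafacial use of the (E)-propenyl terminus (this centre is removed later). The step needs (4+3) closure over (3+2) closure or proton loss and trans over cis fusion; the (E,E)-diene that can reach the s-cis form, the two-carbon tether, low temperature and high dilution should secure both.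

Step 11
Reactants: 18 (3R,3aR,6R,8aR)-6,8a-dimethyl-3-(propan-2-yl)-3-[(triethylsilyl)oxy]-2,3,3a,5,6,8a-hexahydroazulen-4(1H)-one
Product: 19 (3R,3aR,6S,8aS)-6,8a-dimethyl-3-(propan-2-yl)-3-[(triethylsilyl)oxy]octahydroazulen-4(1H)-one
Conditions: H2 (1 atm), Pd/C (5 wt % Pd on carbon), EtOAc, rt
Reagents that add atoms: none
Why: Heterogeneous hydrogenation of the disubstituted C7=C8 olefin; ketone and silyl ether are inert and no centre is changed (the C6 and C8a descriptors change only by priority).

Step 12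
Reactants: 19 (3R,3aR,6S,8aS)-6,8a-dimethyl-3-(propan-2-yl)-3-[(triethylsilyl)oxy]octahydroazulen-4(1H)-one
Product: 20 triethyl{[(3R,3aS,6S,8aS)-6,8a-dimethyl-3-(propan-2-yl)-4-[(trimethylsilyl)oxy]-1,2,3,3a,6,7,8,8a-octahydroazulen-3-yl]oxy}silane
Conditions: LiN(iPr)2 (1.2 equiv), Me3SiCl (1.5 equiv, internal quench), THF, −78 °C; Et3N, pentane work-up
Reagents that add atoms: chlorotrimethylsilane C[Si](C)(C)Cl
Why: Kinetic deprotonation at the unhindered C5 methylene (the C3a methine is shielded by two quaternary neighbours) with in situ silylation should give the C4=C5 trimethylsilyl enol ether without touching the ring-fusion centre or eliminating the β-silyloxy group.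

Step 13
Reactants: 20 triethyl{[(3R,3aS,6S,8aS)-6,8a-dimethyl-3-(propan-2-yl)-4-[(trimethylsilyl)oxy]-1,2,3,3a,6,7,8,8a-octahydroazulen-3-yl]oxy}silane
Product: 21 (3R,3aR,8aS)-6,8a-dimethyl-3-(propan-2-yl)-3-[(triethylsilyl)oxy]-2,3,3a,7,8,8a-hexahydroazulen-4(1H)-one
Conditions: Pd(OAc)2 (1.1 equiv), MeCN, rt
Reagents that add atoms: none
Why: Saegusa–Ito oxidation: the palladium enolate loses the C6 hydrogen by β-hydride elimination to give the conjugated C5=C6 enone, and the transient C6 centre disappears.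

Step 14
Reactants: 21 (3R,3aR,8aS)-6,8a-dimethyl-3-(propan-2-yl)-3-[(triethylsilyl)oxy]-2,3,3a,7,8,8a-hexahydroazulen-4(1H)-one
Product: 22 (3R,3aR,8aS)-3-hydroxy-6,8a-dimethyl-3-(propan-2-yl)-2,3,3a,7,8,8a-hexahydroazulen-4(1H)-one
Conditions: HF·pyridine, pyridine, THF, 0 °C to rt
Reagents that add atoms: none
Why: Fluoride-mediated Si–O cleavage under buffered, non-basic conditions should free the tertiary alcohol without retro-aldol cleavage or dehydration of the β-hydroxy ketone.

Step 15
Reactants: 22 (3R,3aR,8aS)-3-hydroxy-6,8a-dimethyl-3-(propan-2-yl)-2,3,3a,7,8,8a-hexahydroazulen-4(1H)-one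
Product: 23 (3R,3aS,4S,8aS)-6,8a-dimethyl-3-(propan-2-yl)-1,2,3,3a,4,7,8,8a-octahydroazulene-3,4-diol
Conditions: Me4NBH(OAc)3 (5 equiv), MeCN–AcOH (1:1), −30 °C
Reagents that add atoms: none
Why: Hydroxyl-directed (Evans–Saksena) reduction: the borohydride bound to the C3 oxygen delivers hydride to the carbonyl face on which C3–O lies, so the new C4–OH should be anti to C3–OH (4S), and the triacetoxyborohydride does not reduce the enone conjugately.

Step 16
Reactants: 23 (3R,3aS,4S,8aS)-6,8a-dimethyl-3-(propan-2-yl)-1,2,3,3a,4,7,8,8a-octahydroazulene-3,4-diol; 24 4-methoxybenzoyl chloride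
Product: 25 (3R,3aS,4S,8aS)-3-hydroxy-6,8a-dimethyl-3-(propan-2-yl)-1,2,3,3a,4,7,8,8a-octahydroazulen-4-yl 4-methoxybenzoate
Conditions: 24 (1.5 equiv), Et3N, DMAP (0.2 equiv), CH2Cl2, 0 °C to rt
Reagents that add atoms: none
Why: DMAP-catalysed acylation of the secondary allylic alcohol; the tertiary C3 hydroxyl is too hindered to compete.

**Compound list**

1 | but-3-yn-1-ol | C#CCCO | starting material
2 | (E)-1-bromoprop-1-ene | C/C=C/Br | starting material
3 | dimethyl[(1E)-4-[(dimethylalumanyl)oxy]-2-methylbut-1-en-1-yl]alumane | C[Al](C)/C=C(\C)CCO[Al](C)C | intermediate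
4 | (3E,5E)-3-methylhepta-3,5-dien-1-ol | OCC/C(C)=C/C=C/C | intermediate
5 | (2E,4E)-7-iodo-5-methylhepta-2,4-diene | ICC/C(C)=C/C=C/C | intermediate
6 | 4-methylpent-2-yn-1-ol | CC(C)C#CCO | starting material
7 | sodium 2,2-bis(2-methoxyethoxy)-3-(propan-2-yl)-2,5-dihydro-1,2-oxaluminol-2-uide (cyclic alkenylaluminate) | [Na+].CC(C)C1=CCO[Al-]1(OCCOC)OCCOC | intermediate
8 | (2Z)-3-iodo-4-methylpent-2-en-1-ol | OC/C=C(\I)C(C)C | intermediate
9 | [(3E,5E)-3-methylhepta-3,5-dien-1-yl]lithium | [Li]CC/C(C)=C/C=C/C | intermediate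
10 | lithium 9-methoxy-9-[(3E,5E)-3-methylhepta-3,5-dien-1-yl]-9-boranuidabicyclo[3.3.1]nonane | [Li+].CO[B-]1(CC/C(C)=C/C=C/C)C2CCCC1CCC2 | intermediate
11 | (2E,6E,8E)-6-methyl-3-(propan-2-yl)deca-2,6,8-trien-1-ol | OC/C=C(\CC/C(C)=C/C=C/C)C(C)C | intermediate
12 | [(2R,3R)-3-[(3E,5E)-3-methylhepta-3,5-dien-1-yl]-3-(propan-2-yl)oxiran-2-yl]methanol | OC[C@H]1O[C@@]1(C(C)C)CC/C(C)=C/C=C/C | intermediate
13 | (2S,3R)-3-[(3E,5E)-3-methylhepta-3,5-dien-1-yl]-3-(propan-2-yl)oxirane-2-carbaldehyde | O=C[C@H]1O[C@@]1(C(C)C)CC/C(C)=C/C=C/C | intermediate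
14 | 1-[(2R,3R)-3-[(3E,5E)-3-methylhepta-3,5-dien-1-yl]-3-(propan-2-yl)oxiran-2-yl]ethan-1-ol (both carbinol epimers) | CC(O)[C@H]1O[C@@]1(C(C)C)CC/C(C)=C/C=C/C | intermediate
15 | 1-[(2S,3R)-3-[(3E,5E)-3-methylhepta-3,5-dien-1-yl]-3-(propan-2-yl)oxiran-2-yl]ethan-1-one | CC(=O)[C@H]1O[C@@]1(C(C)C)CC/C(C)=C/C=C/C | intermediate
16 | triethyl({1-[(2S,3R)-3-[(3E,5E)-3-methylhepta-3,5-dien-1-yl]-3-(propan-2-yl)oxiran-2-yl]ethenyl}oxy)silane | C=C(O[Si](CC)(CC)CC)[C@H]1O[C@@]1(C(C)C)CC/C(C)=C/C=C/C | intermediate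
17 | trifluoromethanesulfonate salt of 16 silylated (triethylsilyl) at the oxirane oxygen | C=C(O[Si](CC)(CC)CC)[C@H]1[O+]([Si](CC)(CC)CC)[C@@]1(C(C)C)CC/C(C)=C/C=C/C.[O-]S(=O)(=O)C(F)(F)F | intermediate
18 | (3R,3aR,6R,8aR)-6,8a-dimethyl-3-(propan-2-yl)-3-[(triethylsilyl)oxy]-2,3,3a,5,6,8a-hexahydroazulen-4(1H)-one | O=C2C[C@@H](C)C=C[C@@]3(C)CC[C@@](O[Si](CC)(CC)CC)(C(C)C)[C@H]23 | intermediate
19 | (3R,3aR,6S,8aS)-6,8a-dimethyl-3-(propan-2-yl)-3-[(triethylsilyl)oxy]octahydroazulen-4(1H)-one | O=C2C[C@@H](C)CC[C@@]3(C)CC[C@@](O[Si](CC)(CC)CC)(C(C)C)[C@H]23 | intermediate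
20 | triethyl{[(3R,3aS,6S,8aS)-6,8a-dimethyl-3-(propan-2-yl)-4-[(trimethylsilyl)oxy]-1,2,3,3a,6,7,8,8a-octahydroazulen-3-yl]oxy}silane | C[Si](C)(C)OC2=C[C@@H](C)CC[C@@]3(C)CC[C@@](O[Si](CC)(CC)CC)(C(C)C)[C@H]23 | intermediate
21 | (3R,3aR,8aS)-6,8a-dimethyl-3-(propan-2-yl)-3-[(triethylsilyl)oxy]-2,3,3a,7,8,8a-hexahydroazulen-4(1H)-one | O=C2C=C(C)CC[C@@]3(C)CC[C@@](O[Si](CC)(CC)CC)(C(C)C)[C@H]23 | intermediate
22 | (3R,3aR,8aS)-3-hydroxy-6,8a-dimethyl-3-(propan-2-yl)-2,3,3a,7,8,8a-hexahydroazulen-4(1H)-one | O=C2C=C(C)CC[C@@]3(C)CC[C@@](O)(C(C)C)[C@H]23 | intermediate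
23 | (3R,3aS,4S,8aS)-6,8a-dimethyl-3-(propan-2-yl)-1,2,3,3a,4,7,8,8a-octahydroazulene-3,4-diol | O[C@H]2C=C(C)CC[C@@]3(C)CC[C@@](O)(C(C)C)[C@H]23 | intermediate
24 | 4-methoxybenzoyl chloride | COc1ccc(C(=O)Cl)cc1 | starting material
25 | (3R,3aS,4S,8aS)-3-hydroxy-6,8a-dimethyl-3-(propan-2-yl)-1,2,3,3a,4,7,8,8a-octahydroazulen-4-yl 4-methoxybenzoate | COc1ccc(C(=O)O[C@H]2C=C(C)CC[C@@]3(C)CC[C@@](O)(C(C)C)[C@H]23)cc1 | target

**Step count**

Total: 16 steps. Longest linear sequence: 15 steps (steps 1, 2 and 4 to 16; step 3 is a one-step side branch).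

**Steps most likely to fail, with fallbacks**

1. Step 10 (key cycloaddition). The diene terminus that must bond to C3a is fully substituted and carries its methyl group on the inside position. Backside attack on the silylated epoxide may therefore be slow, so that silyl-triflate-induced epoxide rearrangement, proton loss from the allyl cation or (3+2) closure outruns seven-ring closure. The compact transition state may also compete and erode the trans ring fusion. The fallback drops the epoxide-coupled activation and generates a free oxyallyl cation under basic conditions, with stereocontrol from the tether instead of the epoxide C–O bond. It sets out from 15: reductive opening of the epoxy ketone at the α-carbon (SmI2, THF/MeOH, −90 °C) should give the aldol (4S,7E,9E)-4-hydroxy-7-methyl-4-(propan-2-yl)undeca-7,9-dien-2-one F1. Silylation (TESOTf, 2,6-lutidine, −78 °C) gives (4S,7E,9E)-7-methyl-4-(propan-2-yl)-4-[(triethylsilyl)oxy]undeca-7,9-dien-2-one F2. Chlorination of the kinetic methyl enolate (LiN(iPr)2, then TsCl, −78 °C) gives (4S,7E,9E)-1-chloro-7-methyl-4-(propan-2-yl)-4-[(triethylsilyl)oxy]undeca-7,9-dien-2-one F3. Treatment of F3 with Et3N in CF3CH2OH ionizes the α'-enolate to the oxyallyl cation, which should add across the tethered diene with the C3 silyloxy centre controlling the faces; the ring-fusion centre next to the ketone can be equilibrated with base afterwards. The route is rejoined at 18.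

2. Step 15 (directed reduction). Exchange of the hindered tertiary hydroxyl onto boron may be slow, so that undirected hydride attack from the face away from the angular methyl, or conjugate reduction, competes and the wrong C4 configuration results. The fallback accepts external attack and corrects C4 by substitution. It sets out from 22: Luche reduction (NaBH4, CeCl3·7H2O, MeOH, −78 °C) should give the C4 epimer (3R,3aS,4R,8aS)-6,8a-dimethyl-3-(propan-2-yl)-1,2,3,3a,4,7,8,8a-octahydroazulene-3,4-diol F4. Mitsunobu esterification of F4 with 4-methoxybenzoic acid (PPh3, DIAD, THF, 0 °C to rt) inverts C4 and installs the ester in the same operation, so the route is rejoined at 25.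

3. Step 4 (sp3–sp2 coupling). Halogen–lithium exchange next to a conjugated diene may be accompanied by carbolithiation or Wurtz coupling, and slow transfer of the alkyl group from boron may lead to loss of the organometallic before coupling. The fallback forms the same bond at the ester oxidation level by iron catalysis. It sets out from 5: magnesium insertion (Mg, Et2O) gives [(3E,5E)-3-methylhepta-3,5-dien-1-yl]magnesium iodide F5. Separately, purchased ethyl 4-methyl-3-oxopentanoate is converted (Tf2O, aq LiOH, toluene, 0 °C) to ethyl (2Z)-4-methyl-3-{[(trifluoromethyl)sulfonyl]oxy}pent-2-enoate F6. Coupling of F5 with F6 (Fe(acac)3 5 mol %, THF/NMP, −30 °C) with retention should give ethyl (2E,6E,8E)-6-methyl-3-(propan-2-yl)deca-2,6,8-trienoate F7. Reduction of F7 with iBu2AlH (CH2Cl2, −78 °C) returns to the route at 11.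

**Further compounds**

F1 | step 10 | (4S,7E,9E)-4-hydroxy-7-methyl-4-(propan-2-yl)undeca-7,9-dien-2-one | CC(=O)C[C@](O)(C(C)C)CC/C(C)=C/C=C/C
F2 | step 10 | (4S,7E,9E)-7-methyl-4-(propan-2-yl)-4-[(triethylsilyl)oxy]undeca-7,9-dien-2-one | CC(=O)C[C@](O[Si](CC)(CC)CC)(C(C)C)CC/C(C)=C/C=C/C
F3 | step 10 | (4S,7E,9E)-1-chloro-7-methyl-4-(propan-2-yl)-4-[(triethylsilyl)oxy]undeca-7,9-dien-2-one | ClCC(=O)C[C@](O[Si](CC)(CC)CC)(C(C)C)CC/C(C)=C/C=C/C
F4 | step 15 | (3R,3aS,4R,8aS)-6,8a-dimethyl-3-(propan-2-yl)-1,2,3,3a,4,7,8,8a-octahydroazulene-3,4-diol | O[C@@H]2C=C(C)CC[C@@]3(C)CC[C@@](O)(C(C)C)[C@H]23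
F5 | step 4 | [(3E,5E)-3-methylhepta-3,5-dien-1-yl]magnesium iodide | I[Mg]CC/C(C)=C/C=C/C
F6 | step 4 | ethyl (2Z)-4-methyl-3-{[(trifluoromethyl)sulfonyl]oxy}pent-2-enoate | CCOC(=O)/C=C(\OS(=O)(=O)C(F)(F)F)C(C)C
F7 | step 4 | ethyl (2E,6E,8E)-6-methyl-3-(propan-2-yl)deca-2,6,8-trienoate | CCOC(=O)/C=C(\CC/C(C)=C/C=C/C)C(C)C
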